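**Retrosynthetic overview**

- Feature: in the maleimide ring (N1–C2(=O)–C3=C4–C5(=O)), C3 and C4 are each the α-carbon of one of the two carbonyls carried by N1, so the C3–C4 bond joins two enolisable donor carbons of an unsymmetrical N,N-diacylamine.
- C3=C4 is taken back to the C3–C4 single bond of succinimide 18 (dehydrogenated late), and that bond to an oxidative coupling of the two α-carbons in the dilithium bis-enolate of acyclic imide 16.
- Imide 16 comes from N-acylation of arylacetamide 14 (4-hydroxyphenylacetic acid, 2,4-dimethoxybenzylamine, PMBCl) with the chloride of chromanylpropanoic acid 10, itself from Negishi coupling of bromochromane 7 with a zinc homoenolate.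
- Bromochromane 7 comes from Jacobsen epoxidation and benzylic hydride opening of 7-bromo-2,2-dimethyl-2H-chromene 4 (this sets 3S); 4 comes from 4-bromosalicylaldehyde and an isobutenyl Grignard reagent.
- Ring order: the pyran ring of the chroman first (step 1), the pyrrolidine-2,5-dione ring last (step 10), then oxidation to the maleimide; N-DMB, O-PMB and O-TBS all fall in one final acidolysis.

Key step: step 10

Remark: the (S,S)-Jacobsen catalyst is taken to give the (3S,4S)-epoxide, as it does with other 2,2-dimethyl-2H-chromenes (the (R,R)-catalyst would be used if the sense were opposite). The two ring stereocentres made in step 10 are carried as a mixture because step 11 removes both.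

**Route**

Step 1
Reactants: 1 4-bromo-2-hydroxybenzaldehyde; 2 2-methyl-1-propenylmagnesium bromide
Product: 4 7-bromo-2,2-dimethyl-2H-chromene, via allylic alcohol 3 (not isolated)
Conditions: 2 (2.5 equiv), THF, 0 °C → rt; aq. NH4Cl; crude 3, PPTS (10 mol%), PhMe, 70 °C
Reagents that add atoms: none
Why: One equivalent of the Grignard reagent deprotonates the phenol and a second adds to the aldehyde; the benzylic–allylic alcohol 3 then loses water under mild acid to a vinyl o-quinone methide that closes by oxa-6π electrocyclisation (the intermediate of phenol–enal chromene syntheses), which places bromine at C7 without regioisomers.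

Step 2
Reactants: 4 7-bromo-2,2-dimethyl-2H-chromene
Product: 5 (3S,4S)-7-bromo-3,4-epoxy-2,2-dimethylchromane
Conditions: (S,S)-Jacobsen Mn(salen)Cl (3 mol%), 4-phenylpyridine N-oxide (20 mol%), aq. NaOCl (pH 11.3 buffer), CH2Cl2, 0 °C
Reagents that add atoms: sodium hypochlorite, [Na+].[O-]Cl
Why: Jacobsen–Katsuki epoxidation, for which cis-configured aryl-conjugated 2,2-dimethylchromenes are among the best substrates; the (S,S)-salen ligand should direct oxo transfer to the face that gives the (3S,4S)-epoxide, which fixes the only stereocentre of the target.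

Step 3
Reactants: 5 (3S,4S)-7-bromo-3,4-epoxy-2,2-dimethylchromane
Product: 6 (3S)-7-bromo-2,2-dimethylchroman-3-ol
Conditions: LiAlH4 (1.0 equiv), THF, 0 °C → rt; Fieser work-up
Reagents that add atoms: none
Why: SN2 hydride opening of the epoxide at the benzylic C4, which is far more accessible than C3 next to the quaternary C2, leaves the C3–O bond untouched so that the 3S configuration is retained, and the aryl bromide should be inert to LiAlH4 at this temperature.

Step 4
Reactants: 6 (3S)-7-bromo-2,2-dimethylchroman-3-ol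
Product: 7 (3S)-7-bromo-3-(tert-butyldimethylsilyloxy)-2,2-dimethylchromane
Conditions: TBSOTf (1.3 equiv), 2,6-lutidine (2 equiv), CH2Cl2, 0 °C
Reagents that add atoms: tert-butyldimethylsilyl triflate, CC(C)(C)[Si](C)(C)OS(=O)(=O)C(F)(F)F
Why: Silylation with the silyl triflate, chosen because the secondary alcohol is hindered by the neighbouring quaternary carbon and would react slowly with the chloride.

Step 5
Reactants: 7 (3S)-7-bromo-3-(tert-butyldimethylsilyloxy)-2,2-dimethylchromane; 8 (3-ethoxy-3-oxopropyl)zinc bromide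
Product: 9 ethyl 3-[(3S)-3-(tert-butyldimethylsilyloxy)-2,2-dimethylchroman-7-yl]propanoate
Conditions: 8 (1.5 equiv, 0.5 M in THF), Pd(OAc)2 (2 mol%), SPhos (4 mol%), THF, 50 °C
Reagents that add atoms: none
Why: Negishi sp2–sp3 coupling of an aryl bromide with an ester-bearing primary alkylzinc halide, in which the bulky biarylphosphine favours reductive elimination over β-hydride elimination and the silyl ether and ester are tolerated.

Step 6
Reactants: 9 ethyl 3-[(3S)-3-(tert-butyldimethylsilyloxy)-2,2-dimethylchroman-7-yl]propanoate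
Product: 10 3-[(3S)-3-(tert-butyldimethylsilyloxy)-2,2-dimethylchroman-7-yl]propanoic acid
Conditions: LiOH·H2O (3 equiv), THF/MeOH/H2O, rt; 1 M HCl to pH 4, 0 °C
Reagents that add atoms: lithium hydroxide, [Li+].[OH-]
Why: Ester saponification, to which the hindered secondary silyl ether should be stable.

Step 7
Reactants: 11 4-hydroxyphenylacetic acid; 12 2,4-dimethoxybenzylamine
Product: 13 N-(2,4-dimethoxybenzyl)-2-(4-hydroxyphenyl)acetamide
Conditions: EDC·HCl (1.2 equiv), HOBt (1.2 equiv), DMF, 0 °C → rt
Reagents that add atoms: none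
Why: Carbodiimide/HOBt amide coupling, in which the primary amine outcompetes the free phenol for the active ester.

Step 8
Reactants: 13 N-(2,4-dimethoxybenzyl)-2-(4-hydroxyphenyl)acetamide
Product: 14 N-(2,4-dimethoxybenzyl)-2-{4-[(4-methoxybenzyl)oxy]phenyl}acetamide
Conditions: PMBCl (1.1 equiv), K2CO3 (2 equiv), Bu4NI (cat.), DMF, rt → 50 °C
Reagents that add atoms: 4-methoxybenzyl chloride, COc1ccc(CCl)cc1
Why: Williamson etherification in which carbonate deprotonates only the phenol and not the much less acidic amide N–H, giving a phenol ether that withstands LDA yet is acid-labile like the other two protecting groups.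

Step 9
Reactants: 10 3-[(3S)-3-(tert-butyldimethylsilyloxy)-2,2-dimethylchroman-7-yl]propanoic acid; 14 N-(2,4-dimethoxybenzyl)-2-{4-[(4-methoxybenzyl)oxy]phenyl}acetamide
Product: 16 N-(2,4-dimethoxybenzyl)-N-(2-{4-[(4-methoxybenzyl)oxy]phenyl}acetyl)-3-[(3S)-3-(tert-butyldimethylsilyloxy)-2,2-dimethylchroman-7-yl]propanamide, via acid chloride 15 (not isolated)
Conditions: 10, 1-chloro-N,N,2-trimethylprop-1-en-1-amine (1.1 equiv), CH2Cl2, 0 °C → rt, evaporate; 14 (2.2 equiv), LiHMDS (2.2 equiv), THF, −78 °C, then 15 in THF, −78 °C; AcOH (3 equiv), −78 °C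
Reagents that add atoms: none
Why: N-acylation of a lithium amidate by an acid chloride made under neutral (Ghosez) conditions; the second equivalent of the inexpensive amidate takes up the acidic arylacetyl proton of the product, so the imide rests as its enolate until the cold acidic quench.

Step 10
Reactants: 16 N-(2,4-dimethoxybenzyl)-N-(2-{4-[(4-methoxybenzyl)oxy]phenyl}acetyl)-3-[(3S)-3-(tert-butyldimethylsilyloxy)-2,2-dimethylchroman-7-yl]propanamide
Product: 18 N-(2,4-dimethoxybenzyl)-3-{4-[(4-methoxybenzyl)oxy]phenyl}-4-{[(3S)-3-(tert-butyldimethylsilyloxy)-2,2-dimethylchroman-7-yl]methyl}pyrrolidine-2,5-dione (mixture at C3/C4 of the imide ring), via dilithium bis-enolate 17 (not isolated)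
Conditions: 16 added to LDA (2.4 equiv), THF (0.02 M), −78 °C, 20 min; Cu(II) 2-ethylhexanoate (2.4 equiv) in THF, −78 → 0 °C; aq. NH4Cl/NH3
Reagents that add atoms: none
Why: Proposed new method: LDA removes first the arylacetyl proton and then an α-proton of the propanoyl arm, and since amide conjugation is lost in bis-enolate 17 the two N–C(OLi) bonds rotate freely, so the two α-carbons held 1,5 through C(O)–N–C(O) can meet; Cu(II) then oxidises the more electron-rich aryl-conjugated enolate to an α-aryl-α-carbamoyl radical that adds to the carbon terminus of the neighbouring enolate, and the resulting α-amino-ketyl-type radical anion is oxidised at once by the second Cu(II) to the second imide carbonyl (reductive elimination from a C,C-bound copper bis-enolate is an equivalent inner-sphere picture). The closest known reaction types are the Cu(II)- or Fe(III)-mediated oxidative coupling of imide and amide enolates, the intramolecular oxidative coupling of tethered bis-enolates (diester dianions, N,N'-diacyl ureas) and the 5-endo radical cyclisation of α-carbamoyl radicals onto N-vinyl amides; what is new is that the imide nitrogen itself is the only tether. The pyrrolidine-2,5-dione ring closes by a 5-endo-trig radical-to-enolate (or 1,5 radical–radical) union forming C3–C4, which avoids the disfavoured 5-(enolendo)-exo-tet geometry of an ionic alkylation. The new stereocentres C3 and C4 are controlled by nothing beyond a preference for the trans isomer (C3–H is acidic and can equilibrate) and need no control because both become sp2 in step 11, while the remote chroman C3 centre is untouched. The step needs intramolecular C–C coupling to outrun N→C acyl migration, ketene loss and intermolecular dimerisation: inverse addition into excess LDA at −78 °C leaves no neutral imide carbonyl beside an enolate, high dilution suppresses dimerisation, and the single nitrogen tether allows only the cross-coupled product.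

Step 11
Reactants: 18 N-(2,4-dimethoxybenzyl)-3-{4-[(4-methoxybenzyl)oxy]phenyl}-4-{[(3S)-3-(tert-butyldimethylsilyloxy)-2,2-dimethylchroman-7-yl]methyl}pyrrolidine-2,5-dione
Product: 21 N-(2,4-dimethoxybenzyl)-3-{4-[(4-methoxybenzyl)oxy]phenyl}-4-{[(3S)-3-(tert-butyldimethylsilyloxy)-2,2-dimethylchroman-7-yl]methyl}-1H-pyrrole-2,5-dione, via selenide 19 (not isolated), via selenoxide 20 (not isolated)
Conditions: LiHMDS (1.1 equiv), THF, −78 °C; PhSeCl (1.2 equiv), −78 °C; then 30% H2O2 (3 equiv), pyridine, CH2Cl2, 0 °C → rt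
Reagents that add atoms: none
Why: Enolate selenenylation and selenoxide syn-elimination (Reich–Sharpless dehydrogenation): only the aryl-bearing C3–H is acidic enough for LiHMDS, PhSeCl should enter anti to the C4 substituent and hence syn to C4–H, and the selenoxide has no other β-hydrogen, so it can only eliminate into the ring, which erases both transient stereocentres.

Step 12
Reactants: 21 N-(2,4-dimethoxybenzyl)-3-{4-[(4-methoxybenzyl)oxy]phenyl}-4-{[(3S)-3-(tert-butyldimethylsilyloxy)-2,2-dimethylchroman-7-yl]methyl}-1H-pyrrole-2,5-dione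
Product: 22 asperimide C, 3-(4-hydroxyphenyl)-4-{[(3S)-3-hydroxy-2,2-dimethylchroman-7-yl]methyl}-1H-pyrrole-2,5-dione
Conditions: TFA/H2O/anisole (90:5:5), rt → 60 °C
Reagents that add atoms: none
Why: Acidolysis (SN1 cleavage) of three acid-labile groups in one operation, the PMB ether and silyl ether at room temperature and the N-(2,4-dimethoxybenzyl) imide on warming, with anisole trapping the benzyl cations by Friedel–Crafts alkylation and water keeping the secondary alcohol free; the carbinol centre should not ionise because the adjacent C2–O bond destabilises a cation at C3.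

**Compound list**

1 | 4-bromo-2-hydroxybenzaldehyde | O=Cc1ccc(Br)cc1O | starting material
2 | 2-methyl-1-propenylmagnesium bromide (THF solution) | CC(C)=C[Mg]Br | starting material
3 | 5-bromo-2-(1-hydroxy-3-methylbut-2-en-1-yl)phenol (racemic, not isolated) | CC(C)=CC(O)c1ccc(Br)cc1O | intermediate
4 | 7-bromo-2,2-dimethyl-2H-chromene | CC1(C)C=Cc2ccc(Br)cc2O1 | intermediate
5 | (3S,4S)-7-bromo-3,4-epoxy-2,2-dimethylchromane | CC1(C)Oc2cc(Br)ccc2[C@@H]2O[C@H]12 | intermediate
6 | (3S)-7-bromo-2,2-dimethylchroman-3-ol | CC1(C)Oc2cc(Br)ccc2C[C@@H]1O | intermediate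
7 | (3S)-7-bromo-3-(tert-butyldimethylsilyloxy)-2,2-dimethylchromane | CC1(C)Oc2cc(Br)ccc2C[C@@H]1O[Si](C)(C)C(C)(C)C | intermediate
8 | (3-ethoxy-3-oxopropyl)zinc bromide (THF solution) | CCOC(=O)CC[Zn]Br | starting material
9 | ethyl 3-[(3S)-3-(tert-butyldimethylsilyloxy)-2,2-dimethylchroman-7-yl]propanoate | CC1(C)Oc2cc(CCC(=O)OCC)ccc2C[C@@H]1O[Si](C)(C)C(C)(C)C | intermediate
10 | 3-[(3S)-3-(tert-butyldimethylsilyloxy)-2,2-dimethylchroman-7-yl]propanoic acid | CC1(C)Oc2cc(CCC(=O)O)ccc2C[C@@H]1O[Si](C)(C)C(C)(C)C | intermediate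
11 | 4-hydroxyphenylacetic acid | O=C(O)Cc1ccc(O)cc1 | starting material
12 | 2,4-dimethoxybenzylamine | COc1ccc(CN)c(OC)c1 | starting material
13 | N-(2,4-dimethoxybenzyl)-2-(4-hydroxyphenyl)acetamide | COc1ccc(CNC(=O)Cc2ccc(O)cc2)c(OC)c1 | intermediate
14 | N-(2,4-dimethoxybenzyl)-2-{4-[(4-methoxybenzyl)oxy]phenyl}acetamide | COc1ccc(COc2ccc(CC(=O)NCc3ccc(OC)cc3OC)cc2)cc1 | intermediate
15 | 3-[(3S)-3-(tert-butyldimethylsilyloxy)-2,2-dimethylchroman-7-yl]propanoyl chloride (not isolated) | CC1(C)Oc2cc(CCC(Cl)=O)ccc2C[C@@H]1O[Si](C)(C)C(C)(C)C | intermediate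
16 | N-(2,4-dimethoxybenzyl)-N-(2-{4-[(4-methoxybenzyl)oxy]phenyl}acetyl)-3-[(3S)-3-(tert-butyldimethylsilyloxy)-2,2-dimethylchroman-7-yl]propanamide (key-step precursor) | CC1(C)Oc2cc(CCC(=O)N(Cc3ccc(OC)cc3OC)C(=O)Cc3ccc(OCc4ccc(OC)cc4)cc3)ccc2C[C@@H]1O[Si](C)(C)C(C)(C)C | intermediate
17 | dilithium bis-enolate of 16 (not isolated) | CC1(C)Oc2cc(CC=C([O-])N(Cc3ccc(OC)cc3OC)C([O-])=Cc3ccc(OCc4ccc(OC)cc4)cc3)ccc2C[C@@H]1O[Si](C)(C)C(C)(C)C.[Li+].[Li+] | intermediate
18 | N-(2,4-dimethoxybenzyl)-3-{4-[(4-methoxybenzyl)oxy]phenyl}-4-{[(3S)-3-(tert-butyldimethylsilyloxy)-2,2-dimethylchroman-7-yl]methyl}pyrrolidine-2,5-dione (mixture at ring C3/C4; key-step product) | CC1(C)Oc2cc(CC3C(c4ccc(OCc5ccc(OC)cc5)cc4)C(=O)N(Cc4ccc(OC)cc4OC)C3=O)ccc2C[C@@H]1O[Si](C)(C)C(C)(C)C | intermediate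
19 | 3-phenylselanyl derivative of 18 (SePh on the aryl-bearing ring carbon, not isolated) | CC1(C)Oc2cc(CC3C(=O)N(Cc4ccc(OC)cc4OC)C(=O)C3([Se]c5ccccc5)c6ccc(OCc7ccc(OC)cc7)cc6)ccc2C[C@@H]1O[Si](C)(C)C(C)(C)C | intermediate
20 | selenoxide of 19 (not isolated) | CC1(C)Oc2cc(CC3C(=O)N(Cc4ccc(OC)cc4OC)C(=O)C3([Se](=O)c5ccccc5)c6ccc(OCc7ccc(OC)cc7)cc6)ccc2C[C@@H]1O[Si](C)(C)C(C)(C)C | intermediate
21 | N-(2,4-dimethoxybenzyl)-3-{4-[(4-methoxybenzyl)oxy]phenyl}-4-{[(3S)-3-(tert-butyldimethylsilyloxy)-2,2-dimethylchroman-7-yl]methyl}-1H-pyrrole-2,5-dione | CC1(C)Oc2cc(CC3=C(c4ccc(OCc5ccc(OC)cc5)cc4)C(=O)N(Cc4ccc(OC)cc4OC)C3=O)ccc2C[C@@H]1O[Si](C)(C)C(C)(C)C | intermediate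
22 | asperimide C | CC1(C)Oc2cc(CC3=C(c4ccc(O)cc4)C(=O)NC3=O)ccc2C[C@@H]1O | target

**Count**

Total steps: 12. Longest linear sequence: 10 steps (steps 1–6 and 9–12); steps 7–8 form the side branch.

**Steps most likely to fail**

Step 10 (proposed new method). The bis-enolate may fail to close. Before oxidation the imide enolates can rearrange by N→C acyl shift or lose ketene. After the first electron transfer the benzylic radical can dimerise or be oxidised further instead of attacking the second enolate. The fallback replaces the oxidative coupling by a polar aldol condensation, in which the arylacetyl carbon becomes the electrophile. It sets out from imide 16 and returns at maleimide 21, so step 11 is no longer needed. Diazo transfer to the arylacetyl methylene of 16 (p-ABSA, DBU, MeCN) should give the α-diazo imide F1. Oxidation with dimethyldioxirane (acetone, 0 °C) should give the α-keto imide F2. LiHMDS (THF, −78 °C) then enolises the propanoyl arm, which adds to the neighbouring aryl ketone to give the 3-hydroxysuccinimide F3. Dehydration of F3 (MsCl, Et3N) should give 21. This is the ring closure of the known glyoxylate–acetamide maleimide condensation and of 1,4-dicarbonyl aldol cyclisations.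

Step 9. Proton transfer from the acidic methylene of the product to unreacted amidate, O-acylation, or acyl scrambling of the imide enolate on warming may erode the N-acylation. The fallback forms the N–benzyl bond last instead of the N–acyl bond. It sets out from acid 10 (through its chloride 15) and returns at 16. Commercial 2-(4-hydroxyphenyl)acetamide is converted with PMBCl and K2CO3 into 2-{4-[(4-methoxybenzyl)oxy]phenyl}acetamide F4. Its sodium salt (NaH, 2 equiv, THF) is acylated with 15 to give the N–H imide F5, which rests as its harmless N-anion because N–H is its most acidic site. Mitsunobu N-alkylation of F5 with 2,4-dimethoxybenzyl alcohol (PPh3, DIAD) should then give 16.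

Step 12. N-debenzylation of the imide may be slow and force long heating in acid. During that time re-benzylation of the freed phenol and acid-induced opening or dehydration of the chromanol can compete. The fallback exchanges the nitrogen through the anhydride. It sets out from 21 and returns at 22. Hydrolysis of 21 (KOH, EtOH/H2O, reflux; then cold dilute HCl) should give the maleic anhydride F6. Treatment with HMDS and MeOH in DMF at rt should give the N–H maleimide F7. The PMB and silyl ethers of F7 then fall with TFA/H2O/anisole at room temperature to give 22.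

**Further compounds**

F1 | step 10 | N-(2,4-dimethoxybenzyl)-N-(2-diazo-2-{4-[(4-methoxybenzyl)oxy]phenyl}acetyl)-3-[(3S)-3-(tert-butyldimethylsilyloxy)-2,2-dimethylchroman-7-yl]propanamide | CC1(C)Oc2cc(CCC(=O)N(Cc3ccc(OC)cc3OC)C(=O)C(=[N+]=[N-])c3ccc(OCc4ccc(OC)cc4)cc3)ccc2C[C@@H]1O[Si](C)(C)C(C)(C)C
F2 | step 10 | N-(2,4-dimethoxybenzyl)-N-(2-{4-[(4-methoxybenzyl)oxy]phenyl}-2-oxoacetyl)-3-[(3S)-3-(tert-butyldimethylsilyloxy)-2,2-dimethylchroman-7-yl]propanamide | CC1(C)Oc2cc(CCC(=O)N(Cc3ccc(OC)cc3OC)C(=O)C(=O)c3ccc(OCc4ccc(OC)cc4)cc3)ccc2C[C@@H]1O[Si](C)(C)C(C)(C)C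
F3 | step 10 | N-(2,4-dimethoxybenzyl)-3-hydroxy-3-{4-[(4-methoxybenzyl)oxy]phenyl}-4-{[(3S)-3-(tert-butyldimethylsilyloxy)-2,2-dimethylchroman-7-yl]methyl}pyrrolidine-2,5-dione (diastereomer mixture) | CC1(C)Oc2cc(CC3C(=O)N(Cc4ccc(OC)cc4OC)C(=O)C3(O)c5ccc(OCc6ccc(OC)cc6)cc5)ccc2C[C@@H]1O[Si](C)(C)C(C)(C)C
F4 | step 9 | 2-{4-[(4-methoxybenzyl)oxy]phenyl}acetamide | COc1ccc(COc2ccc(CC(N)=O)cc2)cc1
F5 | step 9 | N-(2-{4-[(4-methoxybenzyl)oxy]phenyl}acetyl)-3-[(3S)-3-(tert-butyldimethylsilyloxy)-2,2-dimethylchroman-7-yl]propanamide | CC1(C)Oc2cc(CCC(=O)NC(=O)Cc3ccc(OCc4ccc(OC)cc4)cc3)ccc2C[C@@H]1O[Si](C)(C)C(C)(C)C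
F6 | step 12 | 3-{4-[(4-methoxybenzyl)oxy]phenyl}-4-{[(3S)-3-(tert-butyldimethylsilyloxy)-2,2-dimethylchroman-7-yl]methyl}furan-2,5-dione | CC1(C)Oc2cc(CC3=C(c4ccc(OCc5ccc(OC)cc5)cc4)C(=O)OC3=O)ccc2C[C@@H]1O[Si](C)(C)C(C)(C)C
F7 | step 12 | 3-{4-[(4-methoxybenzyl)oxy]phenyl}-4-{[(3S)-3-(tert-butyldimethylsilyloxy)-2,2-dimethylchroman-7-yl]methyl}-1H-pyrrole-2,5-dione | CC1(C)Oc2cc(CC3=C(c4ccc(OCc5ccc(OC)cc5)cc4)C(=O)NC3=O)ccc2C[C@@H]1O[Si](C)(C)C(C)(C)C
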